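**Retrosynthetic overview**
- Target 19 comes from lactone ketone 16 by one acidic hydrogenolysis that turns the C7 ketone into CH2 and removes the phenol benzyl group.
- Feature the plan rests on: in the lactone ring O1–C2(=O)–C3–C4–C5, C3 is a fully substituted carbinol. With C7 (on C4) at the ketone oxidation level, C4–H is the only acidic C–H of the core. C5 can therefore enter as formaldehyde at C4 (C4–C5), the C5 oxygen closes O1–C2, and C4 then settles under equilibrium control against C3.
- The aldol substrate 12 carries C2 and the C3 oxygen as a pivaldehyde acetal (1,3-dioxolan-4-one). This masks the tertiary alkoxide and makes C2 an activated acyl donor that releases pivaldehyde on ring closure.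
- 12 comes from (S)-malic acid: cis-dioxolanone 3, dianion benzylation with bromide 7 (C3–C7′ bond, sets C3), then thioester and acyl cross-coupling (C7–aryl bond).
- Ring order: the auxiliary dioxolanone forms in step 1 and is destroyed in step 8, where the only ring of the target, the γ-lactone, is closed.

Key step: step 8

Remark on numbering: O1, C2 (carbonyl), C3 (quaternary carbinol), C4, C5 are the lactone atoms; C7 is the benzylic carbon on C4 and C7′ the benzylic carbon on C3.

Remark on the chemistry (assumption): the key-step precursor is handled as its pivaldehyde acetal 12 instead of the free 2-hydroxy methyl ester; skeleton and C3 configuration are the same. Two reasons: alkoxide-mediated ester exchange on a β-oxy aryl ketone invites retro-aldol and E1cB cleavage, and an α-bromoketone is an unreliable electrophile for an ester-type lithium enolate (carbonyl addition, proton transfer). The aryl ketone is therefore introduced after the quaternary centre, by a base-free acyl cross-coupling.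

**Step 1**
Reactants: 1 (S)-malic acid; 2 pivaldehyde
Product: 3 2-[(2S,4S)-2-tert-butyl-5-oxo-1,3-dioxolan-4-yl]acetic acid (cis acetal)
Conditions: p-TsOH·H2O (cat.), H2SO4 (cat.), pentane, reflux, Dean–Stark; recrystallisation
Reagents that add atoms: none
Why: Acid-catalysed acetalisation of the α-hydroxy acid unit should give the five-membered dioxolanone rather than the six-membered dioxanone, the malic stereocentre is untouched and steers the new acetal carbon to the thermodynamically preferred cis (2S) isomer, which crystallisation should enrich.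

**Step 2**
Reactants: 4 syringaldehyde
Product: 5 4-(benzyloxy)-3,5-dimethoxybenzaldehyde
Conditions: BnBr, K2CO3, DMF, 60 °C
Reagents that add atoms: benzyl bromide, BrCc1ccccc1
Why: Williamson etherification of the acidic para-formyl phenol should be clean, and the benzyl group is chosen because it leaves in the final hydrogenolysis.

**Step 3**
Reactants: 5 4-(benzyloxy)-3,5-dimethoxybenzaldehyde
Product: 6 [4-(benzyloxy)-3,5-dimethoxyphenyl]methanol
Conditions: NaBH4, MeOH/THF, 0 °C
Reagents that add atoms: none
Why: Borohydride reduction of an aryl aldehyde is chemoselective, and the ethers are inert.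

**Step 4**
Reactants: 6 [4-(benzyloxy)-3,5-dimethoxyphenyl]methanol
Product: 7 2-(benzyloxy)-5-(bromomethyl)-1,3-dimethoxybenzene
Conditions: PBr3, Et2O, 0 °C; used directly
Reagents that add atoms: phosphorus tribromide, BrP(Br)Br
Why: Bromide displaces the phosphite ester of a primary benzylic alcohol by SN2, and low temperature with immediate use should protect the aryl benzyl ether and the labile bromide.

**Step 5**
Reactants: 3 2-[(2S,4S)-2-tert-butyl-5-oxo-1,3-dioxolan-4-yl]acetic acid; 7 2-(benzyloxy)-5-(bromomethyl)-1,3-dimethoxybenzene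
Product: 9 2-[(2S,4S)-4-{[4-(benzyloxy)-3,5-dimethoxyphenyl]methyl}-2-tert-butyl-5-oxo-1,3-dioxolan-4-yl]acetic acid, via dilithium dianion 8 (not isolated)
Conditions: LiHMDS (2.2 equiv), THF, −78 °C; then 7, −78 → −30 °C; cold aq. HCl work-up
Reagents that add atoms: lithium bis(trimethylsilyl)amide, [Li+].C[Si](C)(C)[N-][Si](C)(C)C (lithium is carried in 8 only)
Why: Enolate alkylation under the self-regeneration-of-stereocentres principle, an established reaction of this malic acetal with benzylic halides: the trigonal ring carbon of the carboxylate/enolate dianion is attacked anti to the tert-butyl group, so the arylmethyl group replaces H with retention and fixes the quaternary (S) centre that becomes C3.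

**Step 6**
Reactants: 9 2-[(2S,4S)-4-{[4-(benzyloxy)-3,5-dimethoxyphenyl]methyl}-2-tert-butyl-5-oxo-1,3-dioxolan-4-yl]acetic acid
Product: 10 S-phenyl 2-[(2S,4S)-4-{[4-(benzyloxy)-3,5-dimethoxyphenyl]methyl}-2-tert-butyl-5-oxo-1,3-dioxolan-4-yl]ethanethioate
Conditions: PhSH, EDC·HCl, DMAP (cat.), CH2Cl2, 0 °C → rt
Reagents that add atoms: benzenethiol, Sc1ccccc1
Why: Steglich-type carbodiimide thioesterification activates the side-chain carboxyl under near-neutral conditions, avoiding an acid chloride (which could acylate the electron-rich syringyl ring intramolecularly to a tetralone) and avoiding strong base (E1cB opening of the acetal).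

**Step 7**
Reactants: 10 S-phenyl thioester; 11 (3,4-dimethoxyphenyl)boronic acid
Product: 12 (2S,5S)-5-{[4-(benzyloxy)-3,5-dimethoxyphenyl]methyl}-2-tert-butyl-5-[2-(3,4-dimethoxyphenyl)-2-oxoethyl]-1,3-dioxolan-4-one (acetal-protected form of the 2-hydroxy-4-oxobutanoate precursor)
Conditions: Pd2(dba)3 (2.5 mol %), tri(2-furyl)phosphine (10 mol %), CuTC (1.5 equiv), THF, 50 °C
Reagents that add atoms: none
Why: The Liebeskind–Srogl coupling of a thioester with an electron-rich arylboronic acid forms the C7–aryl ketone without base, so the dioxolanone, the benzyl ether and the β-oxy carbonyl array should survive and the quaternary centre is not touched.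

**Step 8**
Reactants: 12 (2S,5S)-5-{[4-(benzyloxy)-3,5-dimethoxyphenyl]methyl}-2-tert-butyl-5-[2-(3,4-dimethoxyphenyl)-2-oxoethyl]-1,3-dioxolan-4-one; 13 formaldehyde (37 % aqueous)
Product: 16 (3S,4S)-3-{[4-(benzyloxy)-3,5-dimethoxyphenyl]methyl}-4-(3,4-dimethoxybenzoyl)-3-hydroxyoxolan-2-one, via silyl enol ether 14 (not isolated), via hydroxymethyl ketone 15 (not isolated)
Conditions: TMSOTf (1.2 equiv), Et3N (1.5 equiv), CH2Cl2, 0 °C, pentane extraction; then aq. HCHO, Yb(OTf)3 (10 mol %), THF, rt, extractive work-up; then CSA (20 mol %), CH2Cl2, rt → 40 °C until the C4 epimer ratio is constant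
Reagents that add atoms: trimethylsilyl trifluoromethanesulfonate, C[Si](C)(C)OS(=O)(=O)C(F)(F)F (Me3Si is carried in 14 only; no reagent atoms remain in 16)
Why: Soft enolisation can only give the C4=C7 silyl enol ether 14, because C3 is quaternary and the dioxolanone carbonyl has no α-hydrogen, and its lanthanide-triflate-catalysed aqueous Mukaiyama aldol with formaldehyde forms C4–C5 (the closest known reaction type is the Lewis-acid hydroxymethylation of aryl ketone silyl enol ethers). Under CSA the new C5 hydroxyl attacks the acylal carbonyl C2 in a 5-exo-trig acyl substitution that closes the O1–C2 bond of the lactone and expels the hemiacetal, which collapses to pivaldehyde and the free C3–OH (the known acid-induced lactonisation of γ-hydroxy dioxolanones). The new C4 stereocentre is not set kinetically: it is α to the aryl ketone, epimerises through the enol under the same acid, and the fixed C3 centre should place the aroyl group trans to the bulky C7′ arylmethyl group and cis to the small, hydrogen-bond-donating C3–OH, which is the (3S,4S) isomer. The step needs chemoselectivity against retro-aldol and β-elimination at the β-oxy ketone, which is secured by keeping the C3 oxygen locked in the acetal until the C–C bond exists and by running every operation under neutral to acidic conditions; formaldehyde is washed out before the acid stage so that no formal acetal can form. A second hydroxymethylation is unlikely because 15 and 16 keep only a hindered tertiary α-hydrogen and no silyl enol ether.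

**Step 9**
Reactants: 16 (3S,4S)-3-{[4-(benzyloxy)-3,5-dimethoxyphenyl]methyl}-4-(3,4-dimethoxybenzoyl)-3-hydroxyoxolan-2-one
Product: 19 (3S,4S)-4-[(3,4-dimethoxyphenyl)methyl]-3-hydroxy-3-[(4-hydroxy-3,5-dimethoxyphenyl)methyl]oxolan-2-one, via phenol ketone 17 (not isolated), via benzylic carbinol 18 (not isolated)
Conditions: H2 (3 atm), 10 % Pd/C, AcOH–EtOAc, HClO4 (cat.), rt
Reagents that add atoms: none
Why: Palladium hydrogenolysis cleaves the aryl benzyl ether and, with acid, reduces the para-alkoxy aryl ketone through the carbinol to CH2 by direct benzylic C–O hydrogenolysis (the reaction type used to deoxygenate 7-oxo and 7-hydroxy dibenzylbutyrolactones), so C4 is retained and becomes configurationally fixed once C7 is no longer a carbonyl, while the non-benzylic C3–OH and the lactone are not affected.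

**Compound list**
1 | (S)-malic acid | OC(=O)C[C@H](O)C(=O)O | starting material
2 | pivaldehyde | CC(C)(C)C=O | starting material
3 | 2-[(2S,4S)-2-tert-butyl-5-oxo-1,3-dioxolan-4-yl]acetic acid | OC(=O)C[C@@H]1O[C@H](C(C)(C)C)OC1=O | intermediate
4 | syringaldehyde | COc1cc(C=O)cc(OC)c1O | starting material
5 | 4-(benzyloxy)-3,5-dimethoxybenzaldehyde | COc1cc(C=O)cc(OC)c1OCc1ccccc1 | intermediate
6 | [4-(benzyloxy)-3,5-dimethoxyphenyl]methanol | COc1cc(CO)cc(OC)c1OCc1ccccc1 | intermediate
7 | 2-(benzyloxy)-5-(bromomethyl)-1,3-dimethoxybenzene | COc1cc(CBr)cc(OC)c1OCc1ccccc1 | intermediate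
8 | dilithium 2-[(2S)-2-tert-butyl-5-oxido-1,3-dioxol-4-yl]acetate (carboxylate/enolate dianion of 3, not isolated) | [Li+].[Li+].[O-]C(=O)CC1=C([O-])O[C@@H](C(C)(C)C)O1 | intermediate
9 | 2-[(2S,4S)-4-{[4-(benzyloxy)-3,5-dimethoxyphenyl]methyl}-2-tert-butyl-5-oxo-1,3-dioxolan-4-yl]acetic acid | OC(=O)C[C@]1(Cc2cc(OC)c(OCc3ccccc3)c(OC)c2)O[C@H](C(C)(C)C)OC1=O | intermediate
10 | S-phenyl 2-[(2S,4S)-4-{[4-(benzyloxy)-3,5-dimethoxyphenyl]methyl}-2-tert-butyl-5-oxo-1,3-dioxolan-4-yl]ethanethioate | O=C(Sc1ccccc1)C[C@]1(Cc2cc(OC)c(OCc3ccccc3)c(OC)c2)O[C@H](C(C)(C)C)OC1=O | intermediate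
11 | (3,4-dimethoxyphenyl)boronic acid | COc1ccc(B(O)O)cc1OC | starting material
12 | (2S,5S)-5-{[4-(benzyloxy)-3,5-dimethoxyphenyl]methyl}-2-tert-butyl-5-[2-(3,4-dimethoxyphenyl)-2-oxoethyl]-1,3-dioxolan-4-one | O=C(c1ccc(OC)c(OC)c1)C[C@]1(Cc2cc(OC)c(OCc3ccccc3)c(OC)c2)O[C@H](C(C)(C)C)OC1=O | intermediate
13 | formaldehyde | C=O | starting material
14 | (2S,5S)-5-{[4-(benzyloxy)-3,5-dimethoxyphenyl]methyl}-2-tert-butyl-5-[(Z)-2-(3,4-dimethoxyphenyl)-2-(trimethylsilyloxy)ethenyl]-1,3-dioxolan-4-one (not isolated) | C[Si](C)(C)O/C(c1ccc(OC)c(OC)c1)=C\[C@]1(Cc2cc(OC)c(OCc3ccccc3)c(OC)c2)O[C@H](C(C)(C)C)OC1=O | intermediate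
15 | (2S,5S)-5-{[4-(benzyloxy)-3,5-dimethoxyphenyl]methyl}-2-tert-butyl-5-[1-(3,4-dimethoxyphenyl)-3-hydroxy-1-oxopropan-2-yl]-1,3-dioxolan-4-one (both epimers at the side-chain carbon, not isolated) | O=C(c1ccc(OC)c(OC)c1)C(CO)[C@]1(Cc2cc(OC)c(OCc3ccccc3)c(OC)c2)O[C@H](C(C)(C)C)OC1=O | intermediate
16 | (3S,4S)-3-{[4-(benzyloxy)-3,5-dimethoxyphenyl]methyl}-4-(3,4-dimethoxybenzoyl)-3-hydroxyoxolan-2-one | O=C(c1ccc(OC)c(OC)c1)[C@H]1COC(=O)[C@]1(O)Cc1cc(OC)c(OCc2ccccc2)c(OC)c1 | intermediate
17 | (3S,4S)-4-(3,4-dimethoxybenzoyl)-3-hydroxy-3-[(4-hydroxy-3,5-dimethoxyphenyl)methyl]oxolan-2-one (not isolated) | O=C(c1ccc(OC)c(OC)c1)[C@H]1COC(=O)[C@]1(O)Cc1cc(OC)c(O)c(OC)c1 | intermediate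
18 | (3S,4R)-4-[(3,4-dimethoxyphenyl)(hydroxy)methyl]-3-hydroxy-3-[(4-hydroxy-3,5-dimethoxyphenyl)methyl]oxolan-2-one (ring centres spatially as in 17, both carbinol epimers, not isolated) | OC(c1ccc(OC)c(OC)c1)[C@H]1COC(=O)[C@]1(O)Cc1cc(OC)c(O)c(OC)c1 | intermediate
19 | (3S,4S)-4-[(3,4-dimethoxyphenyl)methyl]-3-hydroxy-3-[(4-hydroxy-3,5-dimethoxyphenyl)methyl]oxolan-2-one | COc1ccc(C[C@H]2COC(=O)[C@]2(O)Cc2cc(OC)c(O)c(OC)c2)cc1OC | target

**Totals**
Total step count: 9. Longest linear sequence: 8 steps (4 → 19, steps 2 to 9).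

**Steps most likely to fail**

Step 8. The one-carbon unit may be lost again by retro-aldol, or the free β-hydroxy ketone may dehydrate to the α-methylene ketone before the lactone closes. The fallback sets out from 12, through its silyl enol ether 14 made as in step 8, and changes the C1 electrophile from an aldehyde to an α-chloro ether. Lewis-acid alkylation of 14 with benzyl chloromethyl ether (TiCl4 or catalytic ZnBr2, CH2Cl2, −78 °C) should give (2S,5S)-5-{[4-(benzyloxy)-3,5-dimethoxyphenyl]methyl}-5-[3-(benzyloxy)-1-(3,4-dimethoxyphenyl)-1-oxopropan-2-yl]-2-tert-butyl-1,3-dioxolan-4-one F1, in which the aldol oxygen is capped and can neither leave nor revert. Neutral hydrogenolysis (H2, Pd(OH)2/C, EtOAc) should then remove both benzyl groups to give (2S,5S)-2-tert-butyl-5-[1-(3,4-dimethoxyphenyl)-3-hydroxy-1-oxopropan-2-yl]-5-[(4-hydroxy-3,5-dimethoxyphenyl)methyl]-1,3-dioxolan-4-one F2. CSA in CH2Cl2 closes the lactone with loss of pivaldehyde and equilibrates C4. The fallback comes back to the route at phenol ketone 17, which the step 9 conditions carry on to 19.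

Step 9. Hydrogenolysis on palladium may stall at the benzylic carbinol, or acid on the catalyst may dehydrate that carbinol to a C4=C7 alkene whose re-hydrogenation would erode C4. The fallback sets out from 16 and separates the two tasks. Homogeneous ionic hydrogenation (excess Et3SiH, TFA, CH2Cl2, 0 °C → rt), the standard reduction of para-alkoxy aryl ketones to methylene by hydride capture of the benzylic cation, should give (3S,4S)-3-{[4-(benzyloxy)-3,5-dimethoxyphenyl]methyl}-4-[(3,4-dimethoxyphenyl)methyl]-3-hydroxyoxolan-2-one F3. Neutral debenzylation (H2, Pd/C, EtOAc) then returns to the route at 19. Any benzyl ether lost already in TFA leads to the same compound.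

Step 7. The electron-rich boronic acid may protodeboronate or homocouple, or oxidative addition into the neopentyl-type thioester may be sluggish, leaving 10 unconverted. The fallback sets out from acid 9 and replaces the cross-coupling by nucleophilic acyl substitution. Amidation (EDC·HCl, MeNHOMe·HCl, N-methylmorpholine, CH2Cl2) should give 2-[(2S,4S)-4-{[4-(benzyloxy)-3,5-dimethoxyphenyl]methyl}-2-tert-butyl-5-oxo-1,3-dioxolan-4-yl]-N-methoxy-N-methylacetamide F4. Commercial (3,4-dimethoxyphenyl)magnesium bromide (THF, −40 → 0 °C) should add once to the Weinreb amide through the stable chelate, the dioxolanone carbonyl being shielded by its quaternary neighbour. The fallback comes back to the route at ketone 12.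

**Further compounds**
F1 | step 8 | (2S,5S)-5-{[4-(benzyloxy)-3,5-dimethoxyphenyl]methyl}-5-[3-(benzyloxy)-1-(3,4-dimethoxyphenyl)-1-oxopropan-2-yl]-2-tert-butyl-1,3-dioxolan-4-one | O=C(c1ccc(OC)c(OC)c1)C(COCc1ccccc1)[C@]1(Cc2cc(OC)c(OCc3ccccc3)c(OC)c2)O[C@H](C(C)(C)C)OC1=O
F2 | step 8 | (2S,5S)-2-tert-butyl-5-[1-(3,4-dimethoxyphenyl)-3-hydroxy-1-oxopropan-2-yl]-5-[(4-hydroxy-3,5-dimethoxyphenyl)methyl]-1,3-dioxolan-4-one | O=C(c1ccc(OC)c(OC)c1)C(CO)[C@]1(Cc2cc(OC)c(O)c(OC)c2)O[C@H](C(C)(C)C)OC1=O
F3 | step 9 | (3S,4S)-3-{[4-(benzyloxy)-3,5-dimethoxyphenyl]methyl}-4-[(3,4-dimethoxyphenyl)methyl]-3-hydroxyoxolan-2-one | COc1ccc(C[C@H]2COC(=O)[C@]2(O)Cc2cc(OC)c(OCc3ccccc3)c(OC)c2)cc1OC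
F4 | step 7 | 2-[(2S,4S)-4-{[4-(benzyloxy)-3,5-dimethoxyphenyl]methyl}-2-tert-butyl-5-oxo-1,3-dioxolan-4-yl]-N-methoxy-N-methylacetamide | CON(C)C(=O)C[C@]1(Cc2cc(OC)c(OCc3ccccc3)c(OC)c2)O[C@H](C(C)(C)C)OC1=O
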